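**Plan**

- Numbering: ring C is the central benzene; C1 carries indole A (unsubstituted), C4 carries indole B (5-prenyl; prenyl = 3-methylbut-2-enyl), and C2, C3, C5, C6 carry methoxy groups. The retrosynthesis first removes the two N-silyl groups and the methyl groups on the oxygens of C2 and C5.
- Ring C is then opened at C5–C6. The para oxygens on C2 and C5 are the carbinol and carbonyl oxygens of a 4-alkenyl-4-hydroxycyclobutenone (ring atoms C2, C3, C4, C5), and C1 and C6 are its alkenyl carbons; this para-dioxygenated, fully substituted ring is what makes the ring expansion possible.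
- The cyclobutenone is cut at C1–C2 into a β-methoxyvinyllithium carrying indole A and an indolyl methoxycyclobutenedione. The dione is cut at the bond from C4 to indole B (3-lithioindole plus dimethyl squarate), and the prenyl bond of indole B leads back to 5-bromoindole and prenyl bromide.
- Forward: arm B (silylation, prenylation, bromination, squarate addition) and arm A (silylation, Wittig, bromination–elimination) are made in parallel and joined by carbonyl addition. Ring C is the only ring formed, in the thermal step, and methylation and desilylation finish the synthesis.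
- Stereochemistry: the target has no stereocentre. The carbinol carbon of the cyclobutenone is racemic and becomes aromatic C2; the enol ether geometry only serves the stability of the vinyllithium and disappears in ring C.

Key step: step 9

Remark: the enol ether of the cyclobutenone is drawn Z (methoxy cis to the four-membered ring), because it comes from the vinyllithium with lithium cis to methoxy, the arrangement that cannot lose lithium methoxide by anti elimination; either geometry would aromatize to the same ring C.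

Remark: the bromination–dehydrobromination of the enol ether is assumed to give mainly the bromide with bromine cis to methoxy, as simple 2-alkoxyvinyl bromides do; any other isomer would be removed by chromatography.

**Route**

Step 1
Reactants: 1 5-bromoindole
Product: 2 5-bromo-1-(triisopropylsilyl)indole
Conditions: NaH, THF, 0 °C; TIPSCl, 0 °C → rt
Reagents that add atoms: triisopropylsilyl chloride, CC(C)[Si](Cl)(C(C)C)C(C)C
Why: N-silylation of the sodium indolide should proceed cleanly, and the bulky silyl group later blocks lithiation at C2 and keeps a 3-lithioindole from rearranging.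

Step 2
Reactants: 2 5-bromo-1-(triisopropylsilyl)indole; 3 prenyl bromide
Product: 5 5-prenyl-1-(triisopropylsilyl)indole, via 5-lithio-1-(triisopropylsilyl)indole 4 (not isolated)
Conditions: t-BuLi (2 equiv), THF, −78 °C; CuBr·SMe2 (10 mol %), prenyl bromide, −78 → 0 °C
Reagents that add atoms: none
Why: Bromine–lithium exchange followed by copper-catalysed allylation of the aryllithium should give the linear prenyl arene, because attack at the disubstituted terminus of prenyl bromide is disfavoured.

Step 3
Reactants: 5 5-prenyl-1-(triisopropylsilyl)indole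
Product: 6 3-bromo-5-prenyl-1-(triisopropylsilyl)indole
Conditions: NBS (1.0 equiv), THF, −78 °C
Reagents that add atoms: N-bromosuccinimide, O=C1CCC(=O)N1Br
Why: Electrophilic bromination at C3, the enamine-like and most nucleophilic position of an N-silylindole, should be much faster at −78 °C than attack of NBS on the trisubstituted alkene.

Step 4
Reactants: 6 3-bromo-5-prenyl-1-(triisopropylsilyl)indole; 7 dimethyl squarate
Product: 11 3-methoxy-4-[5-prenyl-1-(triisopropylsilyl)indol-3-yl]cyclobut-3-ene-1,2-dione, via 3-lithio-5-prenyl-1-(triisopropylsilyl)indole 8 (not isolated), via lithium alkoxide adduct 9 (not isolated), via trifluoroacetate ester 10 (not isolated)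
Conditions: t-BuLi (2 equiv), THF, −78 °C; added to 7, THF, −78 °C; (CF3CO)2O, −78 °C; then H2O, → rt
Reagents that add atoms: water, O
Why: 1,2-Addition of the aryllithium to one squarate carbonyl, then trifluoroacetylation, ionization and hydrolysis of the methoxy-stabilized cation with loss of methanol, is the standard conversion of squaric esters into 3-aryl-4-alkoxycyclobutenediones.

Step 5
Reactants: 12 indole-3-carboxaldehyde
Product: 13 1-(triisopropylsilyl)indole-3-carboxaldehyde
Conditions: NaH, THF, 0 °C; TIPSCl, 0 °C → rt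
Reagents that add atoms: triisopropylsilyl chloride, CC(C)[Si](Cl)(C(C)C)C(C)C
Why: The sodium salt of the vinylogous formamide should silylate on nitrogen to give the stable N-silyl aldehyde.

Step 6
Reactants: 13 1-(triisopropylsilyl)indole-3-carboxaldehyde
Product: 14 3-(2-methoxyvinyl)-1-(triisopropylsilyl)indole (E/Z mixture)
Conditions: MeOCH2PPh3Cl, KN(SiMe3)2, THF, 0 °C; then 13, 0 °C → rt
Reagents that add atoms: (methoxymethyl)triphenylphosphonium chloride, COC[P+](c1ccccc1)(c1ccccc1)c1ccccc1.[Cl-]
Why: Wittig olefination with the methoxymethylene ylide should give the enol ether, and the E/Z mixture is acceptable because both isomers converge in step 7.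

Step 7
Reactants: 14 3-(2-methoxyvinyl)-1-(triisopropylsilyl)indole
Product: 16 (Z)-3-(1-bromo-2-methoxyvinyl)-1-(triisopropylsilyl)indole (bromine cis to methoxy), via 1,2-dibromo ether 15 (not isolated)
Conditions: Br2 (1.0 equiv), CH2Cl2, −78 °C; then i-Pr2NEt, −78 °C → rt
Reagents that add atoms: bromine, BrBr
Why: Bromine addition to the enol ether followed by ionization of the α-bromo ether and loss of the adjacent benzylic proton (bromination–dehydrobromination of enol ethers) should place bromine on the indole-bearing carbon, with the less crowded isomer, bromine cis to methoxy, expected to predominate.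

Step 8
Reactants: 16 (Z)-3-(1-bromo-2-methoxyvinyl)-1-(triisopropylsilyl)indole; 11 3-methoxy-4-[5-prenyl-1-(triisopropylsilyl)indol-3-yl]cyclobut-3-ene-1,2-dione
Product: 19 racemic (Z)-4-hydroxy-3-methoxy-4-{2-methoxy-1-[1-(triisopropylsilyl)indol-3-yl]vinyl}-2-[5-prenyl-1-(triisopropylsilyl)indol-3-yl]cyclobut-2-en-1-one, via cis-2-methoxyvinyllithium 17 (not isolated), via lithium alkoxide 18 (not isolated)
Conditions: t-BuLi (2 equiv), THF, −78 °C; 11 in THF, −78 °C; aq NH4Cl, −78 °C
Reagents that add atoms: none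
Why: Bromine–lithium exchange with retention gives the vinyllithium with lithium cis to methoxy, held by O–Li chelation, which should add to the ketone-like carbonyl next to the methoxy-bearing carbon and not to the vinylogous ester carbonyl (regioselective 1,2-addition of organolithiums to 3-aryl-4-alkoxycyclobutenediones); the carbinol centre forms as a racemate, which does not matter because it becomes aromatic C2.

Step 9
Reactants: 19 racemic (Z)-4-hydroxy-3-methoxy-4-{2-methoxy-1-[1-(triisopropylsilyl)indol-3-yl]vinyl}-2-[5-prenyl-1-(triisopropylsilyl)indol-3-yl]cyclobut-2-en-1-one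
Product: 22 3,6-dimethoxy-2-[1-(triisopropylsilyl)indol-3-yl]-5-[5-prenyl-1-(triisopropylsilyl)indol-3-yl]benzene-1,4-diol, via dienylketene 20 (not isolated), via cyclohexa-2,4-dienone 21 (not isolated)
Conditions: toluene (degassed), 110 °C, Ar; concentrated under Ar and used directly
Reagents that add atoms: none
Why: Heating opens the cyclobutenone by a conrotatory 4π electrocyclic cleavage of the bond between the carbonyl carbon (future C5) and the carbinol carbon (future C2), the hydroxyl turning outward and the alkenyl arm inward, to give dienylketene 20. The ketene carbon then bonds to the methoxy-bearing alkene terminus (C6) in a disrotatory 6π electrocyclization, a six-membered ring closure that forms C5–C6 and gives cyclohexadienone 21, whose enolization delivers the aromatic hydroquinone 22. The closest known reaction is the thermal ring expansion of squarate-derived 4-alkenyl-4-hydroxycyclobutenones to hydroquinones (Moore rearrangement). No stereocentre survives, since the sp3 carbon C6 of 21 is lost on tautomerization. The step needs torquoselectivity (outward hydroxyl, secured by the donor oxygen on the breaking bond, so that the ketene is not captured by the hydroxyl as a furanone) and the correct substitution pattern, which is already fixed by the regiochemistry of step 8; the inward methoxy on C6 meets only the sp-hybridized ketene carbon and should not block closure.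

Step 10
Reactants: 22 3,6-dimethoxy-2-[1-(triisopropylsilyl)indol-3-yl]-5-[5-prenyl-1-(triisopropylsilyl)indol-3-yl]benzene-1,4-diol
Product: 23 3-{2,3,5,6-tetramethoxy-4-[1-(triisopropylsilyl)indol-3-yl]phenyl}-5-prenyl-1-(triisopropylsilyl)indole
Conditions: MeI, K2CO3, acetone, 50 °C, Ar
Reagents that add atoms: iodomethane, CI
Why: Williamson O-methylation of both phenols under anhydrous carbonate conditions should leave the N–Si bonds and the prenyl group untouched, and exclusion of air prevents oxidation to the quinone.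

Step 11
Reactants: 23 3-{2,3,5,6-tetramethoxy-4-[1-(triisopropylsilyl)indol-3-yl]phenyl}-5-prenyl-1-(triisopropylsilyl)indole
Product: 24 3-[4-(1H-indol-3-yl)-2,3,5,6-tetramethoxyphenyl]-5-prenyl-1H-indole (target)
Conditions: Bu4NF, THF, 0 °C → rt; aq work-up
Reagents that add atoms: none
Why: Fluoride-induced cleavage of both N–Si bonds should release the two indole N–H groups without affecting the aryl methyl ethers or the alkene.

**Compound list**

1 | 5-bromoindole | Brc1ccc2[nH]ccc2c1 | starting material
2 | 5-bromo-1-(triisopropylsilyl)indole | Brc1ccc2c(c1)ccn2[Si](C(C)C)(C(C)C)C(C)C | intermediate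
3 | prenyl bromide (1-bromo-3-methylbut-2-ene) | CC(C)=CCBr | starting material
4 | 5-lithio-1-(triisopropylsilyl)indole | [Li]c1ccc2c(c1)ccn2[Si](C(C)C)(C(C)C)C(C)C | intermediate
5 | 5-prenyl-1-(triisopropylsilyl)indole | CC(C)=CCc1ccc2c(c1)ccn2[Si](C(C)C)(C(C)C)C(C)C | intermediate
6 | 3-bromo-5-prenyl-1-(triisopropylsilyl)indole | CC(C)=CCc1ccc2c(c1)c(Br)cn2[Si](C(C)C)(C(C)C)C(C)C | intermediate
7 | dimethyl squarate | COC1=C(OC)C(=O)C1=O | starting material
8 | 3-lithio-5-prenyl-1-(triisopropylsilyl)indole | CC(C)=CCc1ccc2c(c1)c([Li])cn2[Si](C(C)C)(C(C)C)C(C)C | intermediate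
9 | lithium 2,3-dimethoxy-4-oxo-1-[5-prenyl-1-(triisopropylsilyl)indol-3-yl]cyclobut-2-en-1-olate (racemic) | [Li]OC1(c2cn([Si](C(C)C)(C(C)C)C(C)C)c3ccc(CC=C(C)C)cc23)C(OC)=C(OC)C1=O | intermediate
10 | 2,3-dimethoxy-4-oxo-1-[5-prenyl-1-(triisopropylsilyl)indol-3-yl]cyclobut-2-en-1-yl trifluoroacetate (racemic) | O=C(OC1(c2cn([Si](C(C)C)(C(C)C)C(C)C)c3ccc(CC=C(C)C)cc23)C(OC)=C(OC)C1=O)C(F)(F)F | intermediate
11 | 3-methoxy-4-[5-prenyl-1-(triisopropylsilyl)indol-3-yl]cyclobut-3-ene-1,2-dione | COC1=C(c2cn([Si](C(C)C)(C(C)C)C(C)C)c3ccc(CC=C(C)C)cc23)C(=O)C1=O | intermediate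
12 | indole-3-carboxaldehyde | O=Cc1c[nH]c2ccccc12 | starting material
13 | 1-(triisopropylsilyl)indole-3-carboxaldehyde | O=Cc1cn([Si](C(C)C)(C(C)C)C(C)C)c2ccccc12 | intermediate
14 | 3-(2-methoxyvinyl)-1-(triisopropylsilyl)indole, E/Z mixture | COC=Cc1cn([Si](C(C)C)(C(C)C)C(C)C)c2ccccc12 | intermediate
15 | 3-(1,2-dibromo-2-methoxyethyl)-1-(triisopropylsilyl)indole, diastereomer mixture | COC(Br)C(Br)c1cn([Si](C(C)C)(C(C)C)C(C)C)c2ccccc12 | intermediate
16 | (Z)-3-(1-bromo-2-methoxyvinyl)-1-(triisopropylsilyl)indole, bromine cis to methoxy | CO/C=C(\Br)c1cn([Si](C(C)C)(C(C)C)C(C)C)c2ccccc12 | intermediate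
17 | (E)-2-methoxy-1-[1-(triisopropylsilyl)indol-3-yl]vinyllithium, lithium cis to methoxy | CO/C=C(\[Li])c1cn([Si](C(C)C)(C(C)C)C(C)C)c2ccccc12 | intermediate
18 | lithium alkoxide of 19 (racemic, Z) | CO/C=C(/c1cn([Si](C(C)C)(C(C)C)C(C)C)c2ccccc12)C1(O[Li])C(OC)=C(c2cn([Si](C(C)C)(C(C)C)C(C)C)c3ccc(CC=C(C)C)cc23)C1=O | intermediate
19 | racemic (Z)-4-hydroxy-3-methoxy-4-{2-methoxy-1-[1-(triisopropylsilyl)indol-3-yl]vinyl}-2-[5-prenyl-1-(triisopropylsilyl)indol-3-yl]cyclobut-2-en-1-one, methoxy cis to the ring carbon | CO/C=C(/c1cn([Si](C(C)C)(C(C)C)C(C)C)c2ccccc12)C1(O)C(OC)=C(c2cn([Si](C(C)C)(C(C)C)C(C)C)c3ccc(CC=C(C)C)cc23)C1=O | intermediate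
20 | 4-hydroxy-3,6-dimethoxy-5-[1-(triisopropylsilyl)indol-3-yl]-2-[5-prenyl-1-(triisopropylsilyl)indol-3-yl]hexa-1,3,5-trien-1-one (dienylketene, alkenyl arm cis to the ketene) | O=C=C(c1cn([Si](C(C)C)(C(C)C)C(C)C)c2ccc(CC=C(C)C)cc12)/C(OC)=C(O)\C(c1cn([Si](C(C)C)(C(C)C)C(C)C)c2ccccc12)=C/OC | intermediate
21 | racemic 4-hydroxy-3,6-dimethoxy-5-[1-(triisopropylsilyl)indol-3-yl]-2-[5-prenyl-1-(triisopropylsilyl)indol-3-yl]cyclohexa-2,4-dien-1-one | COC1C(=O)C(c2cn([Si](C(C)C)(C(C)C)C(C)C)c3ccc(CC=C(C)C)cc23)=C(OC)C(O)=C1c1cn([Si](C(C)C)(C(C)C)C(C)C)c2ccccc12 | intermediate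
22 | 3,6-dimethoxy-2-[1-(triisopropylsilyl)indol-3-yl]-5-[5-prenyl-1-(triisopropylsilyl)indol-3-yl]benzene-1,4-diol | Oc1c(-c2cn([Si](C(C)C)(C(C)C)C(C)C)c3ccc(CC=C(C)C)cc23)c(OC)c(O)c(-c2cn([Si](C(C)C)(C(C)C)C(C)C)c3ccccc23)c1OC | intermediate
23 | 3-{2,3,5,6-tetramethoxy-4-[1-(triisopropylsilyl)indol-3-yl]phenyl}-5-prenyl-1-(triisopropylsilyl)indole | COc1c(OC)c(-c2cn([Si](C(C)C)(C(C)C)C(C)C)c3ccc(CC=C(C)C)cc23)c(OC)c(OC)c1-c1cn([Si](C(C)C)(C(C)C)C(C)C)c2ccccc12 | intermediate
24 | 3-[4-(1H-indol-3-yl)-2,3,5,6-tetramethoxyphenyl]-5-(3-methylbut-2-enyl)-1H-indole | COc1c(OC)c(-c2c[nH]c3ccc(CC=C(C)C)cc23)c(OC)c(OC)c1-c1c[nH]c2ccccc12 | target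

**Step count and risks**

Total step count: 11. Longest linear sequence: 8 steps (steps 1, 2, 3, 4, 8, 9, 10, 11).

Most likely to fail, in this order: step 7, step 8, step 9.

Step 7. The dibromide may lose HBr in the wrong sense or give the isomer with bromine trans to methoxy. Bromine may also attack the indole ring, or HBr may strip the N-silyl group. The fallback builds the same vinyl anion from a ketone with geometry set by chelation and sets out from 13. Methoxymethyllithium (Bu3SnCH2OMe, n-BuLi, THF, −78 °C) adds to the aldehyde to give 2-methoxy-1-[1-(triisopropylsilyl)indol-3-yl]ethanol F1. MnO2 in CH2Cl2 oxidizes it to 2-methoxy-1-[1-(triisopropylsilyl)indol-3-yl]ethanone F2. LiN(SiMe3)2 forms the chelated enolate with the two oxygens cis, and PhNTf2 traps it as (Z)-2-methoxy-1-[1-(triisopropylsilyl)indol-3-yl]vinyl trifluoromethanesulfonate F3. (Me3Sn)2, Pd(PPh3)4 and LiCl in THF at 60 °C convert it with retention into (Z)-3-[2-methoxy-1-(trimethylstannyl)vinyl]-1-(triisopropylsilyl)indole F4. Tin–lithium exchange with MeLi in THF at −78 °C then gives 17, where the fallback rejoins the route.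

Step 8. The N-silylindol-3-yl group is itself a strong donor that deactivates the ketone carbonyl through the ring double bond, so the vinyllithium may attack the other carbonyl and lead to the meta-bis(indolyl) isomer. The reagent may also lose lithium methoxide if it warms. The fallback weakens the donor by exchanging the silyl group of indole B for a carbamate and sets out from 11. Bu4NF buffered with AcOH in THF at 0 °C gives 3-methoxy-4-(5-prenyl-1H-indol-3-yl)cyclobut-3-ene-1,2-dione F5. Boc2O, Et3N and catalytic DMAP in CH2Cl2 give tert-butyl 3-(2-methoxy-3,4-dioxocyclobut-1-enyl)-5-prenylindole-1-carboxylate F6, in which methoxy is the dominant donor. Addition of 17 at −78 °C should then give racemic tert-butyl 3-{3-hydroxy-2-methoxy-3-[(Z)-2-methoxy-1-(1-triisopropylsilylindol-3-yl)vinyl]-4-oxocyclobut-1-enyl}-5-prenylindole-1-carboxylate F7. Heating in toluene gives tert-butyl 3-{2,5-dihydroxy-3,6-dimethoxy-4-[1-(triisopropylsilyl)indol-3-yl]phenyl}-5-prenylindole-1-carboxylate F8. MeI and K2CO3 give tert-butyl 3-{2,3,5,6-tetramethoxy-4-[1-(triisopropylsilyl)indol-3-yl]phenyl}-5-prenylindole-1-carboxylate F9. NaOMe in MeOH–THF at 60 °C removes both nitrogen groups and the fallback comes back at 24.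

Step 9. Closure with the methoxy turned inward may be slow enough for the hydroxyl to capture the ketene as a furanone, and the electron-rich hydroquinone may oxidize to the quinone during handling. The fallback caps the carbinol oxygen before heating and sets out from 18. In place of the proton quench in step 8, MeOTf is added at −78 °C to give racemic (Z)-3,4-dimethoxy-4-{2-methoxy-1-[1-(triisopropylsilyl)indol-3-yl]vinyl}-2-[5-prenyl-1-(triisopropylsilyl)indol-3-yl]cyclobut-2-en-1-one F10. Thermolysis in toluene at 110 °C (ring expansion of a 4-alkoxy-4-alkenylcyclobutenone) gives 2,3,6-trimethoxy-4-[1-(triisopropylsilyl)indol-3-yl]-5-[5-prenyl-1-(triisopropylsilyl)indol-3-yl]phenol F11, which has no free hydroxyl on the opening ring and cannot form a quinone. Methylation of its single phenol with MeI and K2CO3 returns to the route at 23.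

**Further compounds**

F1 | step 7 | 2-methoxy-1-[1-(triisopropylsilyl)indol-3-yl]ethanol (racemic) | COCC(O)c1cn([Si](C(C)C)(C(C)C)C(C)C)c2ccccc12
F2 | step 7 | 2-methoxy-1-[1-(triisopropylsilyl)indol-3-yl]ethanone | COCC(=O)c1cn([Si](C(C)C)(C(C)C)C(C)C)c2ccccc12
F3 | step 7 | (Z)-2-methoxy-1-[1-(triisopropylsilyl)indol-3-yl]vinyl trifluoromethanesulfonate | CO/C=C(\OS(=O)(=O)C(F)(F)F)c1cn([Si](C(C)C)(C(C)C)C(C)C)c2ccccc12
F4 | step 7 | (Z)-3-[2-methoxy-1-(trimethylstannyl)vinyl]-1-(triisopropylsilyl)indole | CO/C=C(\[Sn](C)(C)C)c1cn([Si](C(C)C)(C(C)C)C(C)C)c2ccccc12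
F5 | step 8 | 3-methoxy-4-(5-prenyl-1H-indol-3-yl)cyclobut-3-ene-1,2-dione | COC1=C(c2c[nH]c3ccc(CC=C(C)C)cc23)C(=O)C1=O
F6 | step 8 | tert-butyl 3-(2-methoxy-3,4-dioxocyclobut-1-enyl)-5-prenylindole-1-carboxylate | COC1=C(c2cn(C(=O)OC(C)(C)C)c3ccc(CC=C(C)C)cc23)C(=O)C1=O
F7 | step 8 | racemic tert-butyl 3-{3-hydroxy-2-methoxy-3-[(Z)-2-methoxy-1-(1-triisopropylsilylindol-3-yl)vinyl]-4-oxocyclobut-1-enyl}-5-prenylindole-1-carboxylate | CO/C=C(/c1cn([Si](C(C)C)(C(C)C)C(C)C)c2ccccc12)C1(O)C(OC)=C(c2cn(C(=O)OC(C)(C)C)c3ccc(CC=C(C)C)cc23)C1=O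
F8 | step 8 | tert-butyl 3-{2,5-dihydroxy-3,6-dimethoxy-4-[1-(triisopropylsilyl)indol-3-yl]phenyl}-5-prenylindole-1-carboxylate | Oc1c(-c2cn(C(=O)OC(C)(C)C)c3ccc(CC=C(C)C)cc23)c(OC)c(O)c(-c2cn([Si](C(C)C)(C(C)C)C(C)C)c3ccccc23)c1OC
F9 | step 8 | tert-butyl 3-{2,3,5,6-tetramethoxy-4-[1-(triisopropylsilyl)indol-3-yl]phenyl}-5-prenylindole-1-carboxylate | COc1c(OC)c(-c2cn(C(=O)OC(C)(C)C)c3ccc(CC=C(C)C)cc23)c(OC)c(OC)c1-c1cn([Si](C(C)C)(C(C)C)C(C)C)c2ccccc12
F10 | step 9 | racemic (Z)-3,4-dimethoxy-4-{2-methoxy-1-[1-(triisopropylsilyl)indol-3-yl]vinyl}-2-[5-prenyl-1-(triisopropylsilyl)indol-3-yl]cyclobut-2-en-1-one | CO/C=C(/c1cn([Si](C(C)C)(C(C)C)C(C)C)c2ccccc12)C1(OC)C(OC)=C(c2cn([Si](C(C)C)(C(C)C)C(C)C)c3ccc(CC=C(C)C)cc23)C1=O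
F11 | step 9 | 2,3,6-trimethoxy-4-[1-(triisopropylsilyl)indol-3-yl]-5-[5-prenyl-1-(triisopropylsilyl)indol-3-yl]phenol | Oc1c(-c2cn([Si](C(C)C)(C(C)C)C(C)C)c3ccc(CC=C(C)C)cc23)c(OC)c(OC)c(-c2cn([Si](C(C)C)(C(C)C)C(C)C)c3ccccc23)c1OC
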